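In a closed, stirred vessel at constant temperature, free catalyst turns substrate into open intermediate and back, while free catalyst and open intermediate also form catalyst intermediate, which reagent carries on to target.

| flask | substrate | reagent | free catalyst | temperature | remark | time |
|---|---|---|---|---|---|---|
| ash | 0.95 M | 1.14 M | 55 mM | 35 °C | run made earlier |  |
| elm | 0.47 M | 1.14 M | 82 mM | 35 °C | run made earlier |  |
| gamma | 0.95 M | 3.00 M | 82 mM | −5 °C |  | 12 d |
| alpha | 0.95 M | 1.14 M | 82 mM | 35 °C |  | 6.0 d |

| run | time / d | open intermediate / % | target / % |
|---|---|---|---|
| ash | 0.250 | 43.6 | 1.0 |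
| ash | 0.500 | 44.3 | 1.2 |
| ash | 0.833 | 44.7 | 2.3 |
| ash | 1.25 | 45.1 | 1.9 |
| ash | 2.00 | 44.4 | 2.6 |
| ash | 4.00 | 41.4 | 5.6 |
| elm | 0.625 | 46.9 | 1.5 |
| elm | 1.25 | 44.4 | 3.7 |
| elm | 1.67 | 43.3 | 6.4 |
| elm | 2.50 | 42.1 | 6.5 |
| elm | 3.00 | 41.8 | 8.8 |
| elm | 4.00 | 39.1 | 11.4 |

(readings scatter by 1 percentage point)

- which one finishes higher in amount of open intermediate, in percent of the substrate charged ("neither" within 2 percentage points) (gamma / alpha / neither)
- amount of open intermediate at the end, in percent of the substrate charged, gamma
- amount of open intermediate at the end, in percent of the substrate charged, alpha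

- the earlier runs were read with a standard deviation of 1 percentage point
- what may be going on: target <-> isomer of the product; reagent + catalyst intermediate -> free catalyst + target; substrate -> decomposition product; substrate + free catalyst <-> free catalyst + open intermediate; free catalyst + open intermediate <-> catalyst intermediate
- the earlier runs do not show what temperature does; that part of a forecast is a guess

Alpha looks nearly the same as the ash run: it differs in free catalyst, 82 mM against 55 mM, and in running to 6.0 d. The ash run stands at 43.6% open intermediate by 0.250 d, early in a run of 4.00 d. The same free catalyst serves opening and closing, so it cancels from the ratio of their two rates, and where they balance, time drops out too. Substrate is not read, so it is counted as what open intermediate and target leave. As a reading at 1.25 d, ash gives 0.851 for Kop, the opening ratio, open intermediate over substrate at balance, an equilibrium constant as read. At 1.25 d, elm gives 0.855 with other charges.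

So ash and alpha should divide their pool alike, with a share s = Kop/(1+Kop) = 46.0% open. They part by what leaves the pool. The reckoning here scales the target of ash, 5.6% at 4.00 d, with free catalyst and time, which takes 12.5% from alpha and leaves 40.2% open, lower than the last ash reading. For gamma the earlier runs show no temperature, so Kop there is a guess; at unchanged Kop the share is 46.0%.

The forecast gave 44% for gamma and 37% for alpha, so gamma higher, noting “The temperature shift of K and the opening rate are guesses”. Its alpha figure is lower than the reckoning here.

The flask gives 84.6% in gamma and 38.3% in alpha, so gamma finishes higher. Gamma ends with 12.0% substrate, a ratio of 7.02 against the read Kop of 0.851, while alpha ends at 0.867.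

    target ⇌ isomer of the product (K = 19.0, k = 6.00 × 10⁻⁵ /min, Ea = 101 kJ/mol, ΔH = −10.0 kJ/mol)
    reagent + catalyst intermediate → free catalyst + target (k = 0.00150 /M/min, Ea = 78.0 kJ/mol)
    substrate → decomposition product (k = 7.00 × 10⁻⁷ /min, Ea = 118 kJ/mol)
    substrate + free catalyst ⇌ free catalyst + open intermediate (K = 0.870, k = 0.0930 /M/min, Ea = 66.0 kJ/mol, ΔH = −58.0 kJ/mol)
    free catalyst + open intermediate ⇌ catalyst intermediate (K = 0.430 /M, k = 0.00860 /M/min, Ea = 65.0 kJ/mol, ΔH = −2.00 kJ/mol)
    (constants at 35 °C)

For the neighbour of alpha with 0.021 M of free catalyst, Kop is kept at 0.851 and the same scaling takes 3.21%, so the reckoning gives 44.5% open. The computed neighbour ends at 44.1%.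

The data stem from a simulated flask for substances that don't exist.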